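The bicyclo[2.2.2]octene is cut at C3′–C4′ and C6′–C5′, which makes the hydroxyisopropyl carbinol carbon on C4′ an acrylate carbonyl carried by the C6 oxygen of seven-membered ring B. The feature exploited is that O6 lies three bonds from spiro C11 on the C7 side of lactone ring C, so the tethered acrylate reaches one face of a spiro cyclohexa-1,3-diene only. One thermal step forms both C–C bonds, the bicyclooctene, a bridging seven-membered lactone and three stereocentres. The precursor is the C6 acrylate of the C11-spiro 4-methylcyclohexa-2,4-diene lactone, with C9 as a TBS ether and C4 as a dioxolane.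

Key step: step 20

Remark: pseudoguaianolide numbering is used (ring A = C1–C5, ring B = C1, C5–C10, lactone ring C = C7, C8, O, C12, C11; "hydroazulane" = the trans-fused ring A/B bicycle with 1α-H and 5β-methyl; β = the face of ring B that carries the C5 methyl; primed carbons belong to the bicyclooctene, and at C4′ endo = toward the C1′=C2′ bridge); it is assumed that the antipode of the chiral ligand in step 1 is the one that makes C1 S.

Step 1
Reactants: 1 2-methylcyclopent-2-en-1-one; 2 vinylmagnesium bromide
Product: 3 (S)-trimethyl[(2-methyl-3-vinylcyclopent-1-en-1-yl)oxy]silane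
Conditions: CuBr·SMe2 (5 mol %), BINOL-derived phosphoramidite ligand L* (10 mol %), TMSCl, Et2O, −78 °C; then Et3N
Reagents that add atoms: chlorotrimethylsilane, C[Si](C)(C)Cl
Why: Copper-catalysed asymmetric conjugate addition of a Grignard reagent to an α-substituted cycloalkenone should deliver the vinyl group to one enone face under ligand control (C1 formed S), and TMSCl traps the magnesium enolate regiospecifically as the tetrasubstituted silyl enol ether needed for the next C–C bond.

Step 2
Reactants: 4 penta-1,4-dien-3-ol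
Product: 5 penta-1,4-dien-3-one
Conditions: MnO2, CH2Cl2, rt; filtered solution used directly
Reagents that add atoms: none
Why: MnO2 oxidation of an allylic alcohol should convert the doubly allylic carbinol cleanly into the dienone, which is used at once as a cold solution because it polymerises on storage.

Step 3
Reactants: 3 (S)-trimethyl[(2-methyl-3-vinylcyclopent-1-en-1-yl)oxy]silane; 5 penta-1,4-dien-3-one
Product: 6 (2S,3S)-2-methyl-2-(3-oxopent-4-en-1-yl)-3-vinylcyclopentan-1-one
Conditions: 5 (3 equiv), TiCl4, CH2Cl2, −78 °C; then H2O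
Reagents that add atoms: none
Why: Mukaiyama–Michael addition of a silyl enol ether to a TiCl4-activated vinyl ketone should join C5 to C6 on the face anti to the C1 vinyl group, so the quaternary centre forms with the new chain trans to vinyl (the later trans ring fusion), while an excess of the dienone limits double addition.

Step 4
Reactants: 6 (2S,3S)-2-methyl-2-(3-oxopent-4-en-1-yl)-3-vinylcyclopentan-1-one
Product: 7 trans-hydroazul-9-ene-4,8-dione (5β-methyl, 1α-H)
Conditions: second-generation Grubbs catalyst (5 mol %), CH2Cl2 (5 mM), 40 °C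
Reagents that add atoms: none
Why: Ring-closing metathesis between the vinyl ketone and the C1 vinyl group should close seven-membered ring B as a conjugated enone with loss of ethene, touching no stereocentre.

Step 5
Reactants: 7 trans-hydroazul-9-ene-4,8-dione
Product: 8 4,4-ethylenedioxyhydroazul-9-en-8-one
Conditions: (TMSOCH2)2, TMSOTf (5 mol %), CH2Cl2, −78 → −20 °C
Reagents that add atoms: 1,2-bis(trimethylsilyloxy)ethane, C[Si](C)(C)OCCO[Si](C)(C)C
Why: Silyl-triflate-catalysed ketalisation with the bis-silyl ether of ethylene glycol is selective for a saturated ketone over a conjugated enone, as in other bicyclic enediones whose cyclopentanone sits next to a quaternary carbon, and the cold aprotic medium should leave the enone in place.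

Step 6
Reactants: 8 4,4-ethylenedioxyhydroazul-9-en-8-one
Product: 9 4,4-ethylenedioxy-10α-methyl-8-(trimethylsilyloxy)hydroazul-8-ene
Conditions: Me2CuLi (from MeLi and CuI), TMSCl, Et2O/THF, −78 °C; Et3N, aq. NaHCO3
Reagents that add atoms: lithium dimethylcuprate, [Li+].C[Cu-]C; chlorotrimethylsilane, C[Si](C)(C)Cl
Why: Cuprate conjugate addition with silyl trapping should place the methyl group on C10 from the α face, anti to the angular C5 methyl that shields the β face of ring B, and keeps the enolate regiodefined as the C8–C9 silyl enol ether.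

Step 7
Reactants: 9 4,4-ethylenedioxy-10α-methyl-8-(trimethylsilyloxy)hydroazul-8-ene
Product: 11 4,4-ethylenedioxy-9β-hydroxy-10α-methylhydroazulan-8-one, via 9β-trimethylsilyloxy ketone 10 (not isolated)
Conditions: mCPBA, CH2Cl2, −20 °C; then citric acid (cat.), MeOH, rt
Reagents that add atoms: 3-chloroperbenzoic acid, OOC(=O)c1cccc(Cl)c1
Why: Rubottom oxidation should epoxidise the enol ether on the face anti to the adjacent 10α-methyl group, and silyl migration followed by methanolysis then gives the 9β-alcohol trans to that methyl group, which is also the more stable epimer of this enolisable centre.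

Step 8
Reactants: 11 4,4-ethylenedioxy-9β-hydroxy-10α-methylhydroazulan-8-one
Product: 12 9β-tert-butyldimethylsilyl ether of 11
Conditions: TBSOTf, 2,6-lutidine, CH2Cl2, −78 → 0 °C
Reagents that add atoms: tert-butyldimethylsilyl triflate, CC(C)(C)[Si](C)(C)OS(=O)(=O)C(F)(F)F
Why: Silylation with a silyl triflate and a hindered pyridine base is the standard protection of a hindered secondary alcohol and is run cold so that the adjacent ketone is not enolised.

Step 9
Reactants: 12 9β-tert-butyldimethylsilyl ether of 11
Product: 14 4,4-ethylenedioxy-9β-(tert-butyldimethylsilyloxy)-10α-methylhydroazul-6-en-8-one, via 8-trimethylsilyloxy-7-ene 13 (not isolated)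
Conditions: LiN(iPr)2, TMSCl, THF, −78 °C; then Pd(OAc)2, MeCN, rt
Reagents that add atoms: chlorotrimethylsilane, C[Si](C)(C)Cl (kept only in intermediate 13)
Why: Saegusa–Ito oxidation: kinetic deprotonation occurs at the C7 methylene and not at the silyloxy-bearing C9 methine, and Pd(OAc)2 then dehydrogenates the enol ether to the C6=C7 enone.

Step 10
Reactants: 14 4,4-ethylenedioxy-9β-(tert-butyldimethylsilyloxy)-10α-methylhydroazul-6-en-8-one
Product: 16 6α-hydroxy-9β-(tert-butyldimethylsilyloxy)-10α-methyl 8-ketone, via 6α-pinacolboryl ketone 15 (not isolated)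
Conditions: B2pin2, CuCl (5 mol %), Xantphos (5 mol %), NaOtBu (10 mol %), MeOH, THF, rt; then NaBO3·4H2O, THF/H2O, rt
Reagents that add atoms: bis(pinacolato)diboron, CC1(C)OB(OC1(C)C)B1OC(C)(C)C(C)(C)O1 (kept only in intermediate 15); sodium perborate, [Na+].[O-]OB=O
Why: Copper-catalysed conjugate borylation of an enone followed by stereoretentive oxidation of the C–B bond should place oxygen on C6 from the α face, anti to the angular methyl on the neighbouring C5, giving the 6α-alcohol as a β-hydroxy ketone under conditions too mild for retro-aldol cleavage.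

Step 11
Reactants: 16 6α-hydroxy-9β-(tert-butyldimethylsilyloxy)-10α-methyl 8-ketone
Product: 17 6α-triethylsilyl ether of 16
Conditions: TESOTf, 2,6-lutidine, CH2Cl2, −78 °C
Reagents that add atoms: triethylsilyl triflate, CC[Si](CC)(CC)OS(=O)(=O)C(F)(F)F
Why: Silyl ether formation under non-basic triflate conditions protects O6 with a group that buffered fluoride will later remove in the presence of the C9 TBS ether.

Step 12
Reactants: 17 6α-triethylsilyl ether of 16; 18 ethyl iodoacetate
Product: 19 7β-(2-ethoxy-2-oxoethyl)-6α-(triethylsilyloxy)-9β-(tert-butyldimethylsilyloxy)-10α-methyl 8-ketone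
Conditions: LiN(iPr)2, THF, −78 °C; then 18, DMPU, −78 → −40 °C
Reagents that add atoms: none
Why: Kinetic enolate alkylation with an α-iodo ester: the base removes a C7 proton, the electrophile enters anti to the neighbouring 6α-silyloxy group to give the 7β side chain, and this ketone α-centre stays correctable by equilibration to the same trans-6,7 arrangement.

Step 13
Reactants: 19 7β-(2-ethoxy-2-oxoethyl) 8-ketone
Product: 21 hydroazulene 12,8β-olide (C11H2; 6α-OTES; 9β-OTBS), via 8β-hydroxy ester 20 (not isolated)
Conditions: NaBH4, MeOH/THF, 0 °C; then PPTS (cat.), PhMe, 50 °C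
Reagents that add atoms: none
Why: Borohydride reduction and lactonisation of the resulting γ-hydroxy ester: hydride should attack C8 from the α face, anti to both flanking β substituents (the C7 side chain and the C9 silyloxy group), so the 8β-alcohol is cis to the ester chain and closes the cis-fused γ-lactone while O6 is blocked.

Step 14
Reactants: 21 hydroazulene 12,8β-olide; 22 ethyl formate
Product: 23 11-formyl lactone (C11 epimers in equilibrium with the hydroxymethylene tautomer)
Conditions: LiN(iPr)2, THF, −78 °C; 22, −78 → 0 °C; aq. HCl to pH 4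
Reagents that add atoms: none
Why: Claisen-type formylation of a lactone enolate works because C11 is the only enolisable position and the product is held as its stabilised hydroxymethylene enolate until work-up.

Step 15
Reactants: 23 11-formyl lactone; 24 methyl vinyl ketone
Product: 26 spiro cyclohexenone lactone (C1′ ketone; C2′=C3′), via 11-formyl-11-(3-oxobutyl) lactone 25 (not isolated)
Conditions: Et3N (cat.), CH2Cl2, rt; then pyrrolidine, AcOH (0.3 equiv each), PhMe, 70 °C
Reagents that add atoms: none
Why: Robinson-type spiroannulation (amine-base Michael addition, then enamine aldol condensation onto the non-enolisable aldehyde): the enone should attack C11 on the convex face of the cis-fused lactone, anti to C6, so that C13 ends syn to H7 and the formyl carbon (C3′) syn to C6, which is the C11 configuration of the target.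

Step 16
Reactants: 26 spiro cyclohexenone lactone
Product: 27 spiro dienyl triflate (C1′–OTf; C6′=C1′ and C2′=C3′)
Conditions: KN(SiMe3)2, THF, −78 °C; PhNTf2; aq. NH4Cl
Reagents that add atoms: N-phenylbis(trifluoromethanesulfonimide), O=S(=O)(N(c1ccccc1)S(=O)(=O)C(F)(F)F)C(F)(F)F
Why: Kinetic enolisation of a 4,4-disubstituted cyclohexenone occurs at the α′ methylene (C6′) to give the cross-conjugated dienolate, which the triflimide traps on oxygen as the 2-triflyloxy-1,3-diene; the lactone has no α hydrogen left.

Step 17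
Reactants: 27 spiro dienyl triflate
Product: 28 spiro 4-methylcyclohexa-2,4-diene lactone with 6α-OTES
Conditions: MeZnCl, Pd(PPh3)4 (5 mol %), THF, 50 °C
Reagents that add atoms: methylzinc chloride, C[Zn]Cl
Why: Negishi cross-coupling of an alkenyl triflate with a methylzinc reagent replaces the triflate by methyl without moving either double bond, so the diene is fixed as C6′=C1′–C2′=C3′ and no dehydration regiochemistry has to be controlled.

Step 18
Reactants: 28 spiro 4-methylcyclohexa-2,4-diene lactone with 6α-OTES
Product: 29 6α-alcohol of the spiro diene lactone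
Conditions: HF·pyridine, pyridine, THF, 0 °C
Reagents that add atoms: none
Why: Fluoride cleavage of silyl ethers is much faster for a triethylsilyl than for a TBS ether, so pyridine-buffered HF should free only O6 while the dioxolane and the diene tolerate the buffered medium.

Step 19
Reactants: 29 6α-alcohol of the spiro diene lactone; 30 acryloyl chloride
Product: 31 6α-acrylate of the spiro diene lactone (key-step precursor)
Conditions: Et3N, DMAP (cat.), CH2Cl2, −20 → 0 °C
Reagents that add atoms: none
Why: DMAP-catalysed acylation of a secondary alcohol with an acid chloride should give the acrylate when run cold and briefly, which also keeps the acrylate from polymerising.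

Step 20
Reactants: 31 6α-acrylate of the spiro diene lactone
Product: 32 lactone-bridged bicyclo[2.2.2]octene (C4′ carbonyl exo and bridged to O6; C4′ epimer of the target series)
Conditions: BHT (cat.), PhMe (0.01 M), 170 °C, sealed tube
Reagents that add atoms: none
Why: On heating, the acrylate π bond adds suprafacially to the cyclohexa-1,3-diene in a concerted, thermally allowed [4+2] cycloaddition that forms C3′–C4′ and C6′–C5′ together. The closest known reaction type is the ester-tethered intramolecular Diels–Alder reaction of cyclohexa-1,3-dienes, which gives lactone-fused bicyclo[2.2.2]octenes. The new six-membered carbocycle (C6′, C1′, C2′, C3′, C4′, C5′) closes by the cycloaddition itself, and the seven-membered lactone (O6, C6, C7, C11, C3′, C4′, carbonyl carbon) closes in the fused mode of a tether attached at a diene terminus as the C3′–C4′ bond forms. C3′ and C6′ are set by the choice of diene face, which the existing C11 configuration dictates because the tether runs through C7 and reaches only the face syn to C7, and C4′ is set by the tether, which holds the carbonyl over the C11–C13 bridge (exo). The step needs addition on the more hindered C7-side face with the carbonyl-bearing carbon bonding to C3′; both are enforced by the five-atom tether, and this regiochemistry coincides with the preference of a 2-methyl diene for the para adduct. The exo carbonyl is the C4′ epimer of the target and is corrected once the bridge is opened.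

Step 21
Reactants: 32 lactone-bridged bicyclo[2.2.2]octene
Product: 34 4′-endo-acetyl 6α-alcohol, via 4′-exo-acetyl 6α-alcohol 33 (not isolated)
Conditions: MeLi (1.1 equiv), THF, −78 °C; AcOH; then DBU (cat.), PhMe, rt
Reagents that add atoms: methyllithium, [Li]C
Why: Mono-addition of an organolithium to a lactone followed by amidine-mediated epimerisation α to the ketone: the strained seven-membered bridge is far more electrophilic than the γ-lactone on quaternary C11 and its tetrahedral adduct persists until the quench, after which DBU should move the acetyl group from the crowded exo position beside C7 to the endo position, where it can no longer close onto O6.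

Step 22
Reactants: 34 4′-endo-acetyl 6α-alcohol
Product: 35 4′-endo-(2-hydroxypropan-2-yl) 6α-alcohol
Conditions: MeLi, CeCl3, THF, −78 °C; aq. NH4Cl
Reagents that add atoms: methyllithium, [Li]C
Why: Organocerium addition to a ketone: the weakly basic reagent should add to the hindered methyl ketone without enolising it and ignore the α-quaternary γ-lactone at −78 °C, and no new stereocentre arises because the carbinol carbon carries two methyl groups.

Step 23
Reactants: 35 4′-endo-(2-hydroxypropan-2-yl) 6α-alcohol; 36 tiglic acid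
Product: 38 6α-tiglate of 35, via tiglic 2,4,6-trichlorobenzoic anhydride 37 (not isolated)
Conditions: 36, 2,4,6-Cl3C6H2COCl, Et3N, THF, rt; then 35, DMAP, PhMe, 60 °C
Reagents that add atoms: 2,4,6-trichlorobenzoyl chloride, O=C(Cl)c1c(Cl)cc(Cl)cc1Cl (kept only in intermediate 37)
Why: Yamaguchi esterification: the mixed anhydride should acylate the hindered secondary O6 under DMAP catalysis while the tertiary alcohol stays free, and the E geometry of the acid is carried over unchanged.

Step 24
Reactants: 38 6α-tiglate of 35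
Product: 39 C4 ketone (6α-tiglate; 9β-OTBS; tertiary alcohol)
Conditions: PPTS, acetone/H2O, 60 °C
Reagents that add atoms: water, O
Why: Acid-catalysed ketal hydrolysis with a pyridinium salt in wet acetone should release the C4 ketone without cleaving the secondary TBS ether, dehydrating the tertiary alcohol or hydrolysing the esters.

Step 25
Reactants: 39 C4 ketone
Product: 41 2-en-4-one bearing the tertiary O-TMS ether, via 4-trimethylsilyloxy-3-ene 40 (not isolated)
Conditions: TMSOTf, Et3N, CH2Cl2, 0 °C; then Pd(OAc)2, MeCN, rt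
Reagents that add atoms: trimethylsilyl triflate, C[Si](C)(C)OS(=O)(=O)C(F)(F)F
Why: Saegusa–Ito oxidation: because C5 is quaternary the ketone can enolise only toward C3, so dehydrogenation can place the double bond only at C2=C3, and the tertiary alcohol is merely silylated in passing.

Step 26
Reactants: 41 2-en-4-one bearing the tertiary O-TMS ether
Product: 42 CNP0185323.3
Conditions: HF·pyridine, THF, 0 °C → rt
Reagents that add atoms: none
Why: Fluoride-mediated desilylation with HF·pyridine should remove the C9 TBS and the tertiary TMS groups under mildly acidic conditions that leave the enone, the tiglate and the lactone intact.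

Compound list
1 | 2-methylcyclopent-2-en-1-one | CC1=CCCC1=O | starting material
2 | vinylmagnesium bromide | C=C[Mg]Br | starting material
3 | (S)-trimethyl[(2-methyl-3-vinylcyclopent-1-en-1-yl)oxy]silane | C=C[C@@H]1CCC(O[Si](C)(C)C)=C1C | intermediate
4 | penta-1,4-dien-3-ol | C=CC(O)C=C | starting material
5 | penta-1,4-dien-3-one | C=CC(=O)C=C | intermediate
6 | (2S,3S)-2-methyl-2-(3-oxopent-4-en-1-yl)-3-vinylcyclopentan-1-one (chain trans to vinyl) | C=C[C@@H]1CCC(=O)[C@@]1(C)CCC(=O)C=C | intermediate
7 | trans-hydroazul-9-ene-4,8-dione (C4 and C8 ketones, C9=C10, 5β-methyl, 1α-H) | C1CC(=O)C=C[C@@H]2CCC(=O)[C@]21C | intermediate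
8 | 4,4-ethylenedioxyhydroazul-9-en-8-one (5β-methyl, 1α-H) | C1CC(=O)C=C[C@@H]2CCC3(OCCO3)[C@]21C | intermediate
9 | 4,4-ethylenedioxy-10α-methyl-8-(trimethylsilyloxy)hydroazul-8-ene | C1CC(O[Si](C)(C)C)=C[C@@H](C)[C@@H]2CCC3(OCCO3)[C@]21C | intermediate
10 | 4,4-ethylenedioxy-10α-methyl-9β-(trimethylsilyloxy)hydroazulan-8-one (not isolated) | C1CC(=O)[C@H](O[Si](C)(C)C)[C@@H](C)[C@@H]2CCC3(OCCO3)[C@]21C | intermediate
11 | 4,4-ethylenedioxy-9β-hydroxy-10α-methylhydroazulan-8-one | C1CC(=O)[C@H](O)[C@@H](C)[C@@H]2CCC3(OCCO3)[C@]21C | intermediate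
12 | 9β-tert-butyldimethylsilyl ether of 11 | C1CC(=O)[C@H](O[Si](C)(C)C(C)(C)C)[C@@H](C)[C@@H]2CCC3(OCCO3)[C@]21C | intermediate
13 | 8-trimethylsilyloxy-7-ene of 12 (not isolated) | C1C=C(O[Si](C)(C)C)[C@H](O[Si](C)(C)C(C)(C)C)[C@@H](C)[C@@H]2CCC3(OCCO3)[C@]21C | intermediate
14 | 4,4-ethylenedioxy-9β-(tert-butyldimethylsilyloxy)-10α-methylhydroazul-6-en-8-one | C1=CC(=O)[C@H](O[Si](C)(C)C(C)(C)C)[C@@H](C)[C@@H]2CCC3(OCCO3)[C@]21C | intermediate
15 | 6α-(pinacolboryl) 8-ketone (not isolated) | CC1(C)OB([C@H]2CC(=O)[C@H](O[Si](C)(C)C(C)(C)C)[C@@H](C)[C@@H]3CCC4(OCCO4)[C@]32C)OC1(C)C | intermediate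
16 | 6α-hydroxy-9β-(tert-butyldimethylsilyloxy)-10α-methyl 8-ketone (C4 dioxolane) | O[C@H]1CC(=O)[C@H](O[Si](C)(C)C(C)(C)C)[C@@H](C)[C@@H]2CCC3(OCCO3)[C@]21C | intermediate
17 | 6α-triethylsilyl ether of 16 | CC[Si](CC)(CC)O[C@H]1CC(=O)[C@H](O[Si](C)(C)C(C)(C)C)[C@@H](C)[C@@H]2CCC3(OCCO3)[C@]21C | intermediate
18 | ethyl iodoacetate | CCOC(=O)CI | starting material
19 | 7β-(2-ethoxy-2-oxoethyl)-6α-(triethylsilyloxy)-9β-(tert-butyldimethylsilyloxy)-10α-methyl 8-ketone | CC[Si](CC)(CC)O[C@H]1[C@H](CC(=O)OCC)C(=O)[C@H](O[Si](C)(C)C(C)(C)C)[C@@H](C)[C@@H]2CCC3(OCCO3)[C@]21C | intermediate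
20 | 8β-hydroxy ester from 19 (not isolated) | CC[Si](CC)(CC)O[C@H]1[C@H](CC(=O)OCC)[C@H](O)[C@H](O[Si](C)(C)C(C)(C)C)[C@@H](C)[C@@H]2CCC3(OCCO3)[C@]21C | intermediate
21 | hydroazulene 12,8β-olide (cis-fused γ-lactone, C11H2, 6α-OTES, 9β-OTBS, 10α-methyl, C4 dioxolane) | CC[Si](CC)(CC)O[C@H]1[C@H]2[C@H](OC(=O)C2)[C@H](O[Si](C)(C)C(C)(C)C)[C@@H](C)[C@@H]2CCC3(OCCO3)[C@]21C | intermediate
22 | ethyl formate | CCOC=O | starting material
23 | 11-formyl lactone (C11 epimers, hydroxymethylene tautomer in equilibrium) | CC[Si](CC)(CC)O[C@H]1[C@H]2[C@H](OC(=O)C2C=O)[C@H](O[Si](C)(C)C(C)(C)C)[C@@H](C)[C@@H]2CCC3(OCCO3)[C@]21C | intermediate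
24 | methyl vinyl ketone | CC(=O)C=C | starting material
25 | 11-formyl-11-(3-oxobutyl) lactone, oxobutyl chain syn to H7 (not isolated) | CC[Si](CC)(CC)O[C@H]1[C@H]2[C@H](OC(=O)[C@]2(C=O)CCC(C)=O)[C@H](O[Si](C)(C)C(C)(C)C)[C@@H](C)[C@@H]2CCC3(OCCO3)[C@]21C | intermediate
26 | spiro cyclohexenone lactone (C1′ ketone, C2′=C3′, C3′ syn to C6) | CC[Si](CC)(CC)O[C@H]1[C@H]2[C@H](OC(=O)[C@]23CCC(=O)C=C3)[C@H](O[Si](C)(C)C(C)(C)C)[C@@H](C)[C@@H]2CCC3(OCCO3)[C@]21C | intermediate
27 | spiro dienyl triflate (C1′–OTf, C6′=C1′, C2′=C3′) | CC[Si](CC)(CC)O[C@H]1[C@H]2[C@H](OC(=O)[C@]23CC=C(OS(=O)(=O)C(F)(F)F)C=C3)[C@H](O[Si](C)(C)C(C)(C)C)[C@@H](C)[C@@H]2CCC3(OCCO3)[C@]21C | intermediate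
28 | spiro 4-methylcyclohexa-2,4-diene lactone, 6α-OTES | CC[Si](CC)(CC)O[C@H]1[C@H]2[C@H](OC(=O)[C@]23CC=C(C)C=C3)[C@H](O[Si](C)(C)C(C)(C)C)[C@@H](C)[C@@H]2CCC3(OCCO3)[C@]21C | intermediate
29 | spiro 4-methylcyclohexa-2,4-diene lactone, 6α-alcohol | O[C@H]1[C@H]2[C@H](OC(=O)[C@]23CC=C(C)C=C3)[C@H](O[Si](C)(C)C(C)(C)C)[C@@H](C)[C@@H]2CCC3(OCCO3)[C@]21C | intermediate
30 | acryloyl chloride | C=CC(Cl)=O | starting material
31 | 6α-acrylate of the spiro cyclohexadiene lactone (key-step precursor) | C=CC(=O)O[C@H]1[C@H]2[C@H](OC(=O)[C@]23CC=C(C)C=C3)[C@H](O[Si](C)(C)C(C)(C)C)[C@@H](C)[C@@H]2CCC3(OCCO3)[C@]21C | intermediate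
32 | lactone-bridged bicyclo[2.2.2]octene (C4′ carbonyl exo, bridged to O6; C4′ epimer of the target series) | O=C1O[C@H]2[C@H]3[C@H](OC(=O)[C@]34C[C@@H]5C[C@H]1[C@H]4C=C5C)[C@H](O[Si](C)(C)C(C)(C)C)[C@@H](C)[C@@H]3CCC4(OCCO4)[C@]32C | intermediate
33 | 4′-exo-acetyl 6α-alcohol (not isolated; may rest as its hemiketal) | O[C@H]1[C@H]2[C@H](OC(=O)[C@]23C[C@@H]2C[C@H](C(C)=O)[C@H]3C=C2C)[C@H](O[Si](C)(C)C(C)(C)C)[C@@H](C)[C@@H]2CCC3(OCCO3)[C@]21C | intermediate
34 | 4′-endo-acetyl 6α-alcohol | O[C@H]1[C@H]2[C@H](OC(=O)[C@]23C[C@@H]2C[C@@H](C(C)=O)[C@H]3C=C2C)[C@H](O[Si](C)(C)C(C)(C)C)[C@@H](C)[C@@H]2CCC3(OCCO3)[C@]21C | intermediate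
35 | 4′-endo-(2-hydroxypropan-2-yl) 6α-alcohol | O[C@H]1[C@H]2[C@H](OC(=O)[C@]23C[C@@H]2C[C@@H](C(C)(C)O)[C@H]3C=C2C)[C@H](O[Si](C)(C)C(C)(C)C)[C@@H](C)[C@@H]2CCC3(OCCO3)[C@]21C | intermediate
36 | tiglic acid | C/C=C(\C)C(=O)O | starting material
37 | (E)-2-methylbut-2-enoic 2,4,6-trichlorobenzoic anhydride (not isolated) | C/C=C(\C)C(=O)OC(=O)c1c(Cl)cc(Cl)cc1Cl | intermediate
38 | 6α-tiglate of 35 (C4 dioxolane, 9β-OTBS) | C/C=C(\C)C(=O)O[C@H]1[C@H]2[C@H](OC(=O)[C@]23C[C@@H]2C[C@@H](C(C)(C)O)[C@H]3C=C2C)[C@H](O[Si](C)(C)C(C)(C)C)[C@@H](C)[C@@H]2CCC3(OCCO3)[C@]21C | intermediate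
39 | C4 ketone (6α-tiglate, 9β-OTBS, tertiary alcohol) | C/C=C(\C)C(=O)O[C@H]1[C@H]2[C@H](OC(=O)[C@]23C[C@@H]2C[C@@H](C(C)(C)O)[C@H]3C=C2C)[C@H](O[Si](C)(C)C(C)(C)C)[C@@H](C)[C@@H]2CCC(=O)[C@]21C | intermediate
40 | 4-trimethylsilyloxy-3-ene with tertiary O-TMS ether (not isolated) | C/C=C(\C)C(=O)O[C@H]1[C@H]2[C@H](OC(=O)[C@]23C[C@@H]2C[C@@H](C(C)(C)O[Si](C)(C)C)[C@H]3C=C2C)[C@H](O[Si](C)(C)C(C)(C)C)[C@@H](C)[C@@H]2CC=C(O[Si](C)(C)C)[C@]21C | intermediate
41 | 2-en-4-one with tertiary O-TMS ether and 9β-OTBS | C/C=C(\C)C(=O)O[C@H]1[C@H]2[C@H](OC(=O)[C@]23C[C@@H]2C[C@@H](C(C)(C)O[Si](C)(C)C)[C@H]3C=C2C)[C@H](O[Si](C)(C)C(C)(C)C)[C@@H](C)[C@@H]2C=CC(=O)[C@]21C | intermediate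
42 | CNP0185323.3 | C/C=C(\C)C(=O)O[C@H]1[C@H]2[C@H](OC(=O)[C@]23C[C@@H]2C[C@@H](C(C)(C)O)[C@H]3C=C2C)[C@H](O)[C@@H](C)[C@@H]2C=CC(=O)[C@]21C | target

Total step count: 26. Longest linear sequence: 25 steps (steps 1 and 3–26 from compound 1; step 2 is a one-step side branch).

Steps most likely to fail

Step 20. The cycloaddition may be too slow, because the ester must adopt its less stable conformation inside a seven-membered transition-state ring, so that [1,5]-hydrogen migration in the diene or radical polymerisation of the acrylate overtakes it. The fallback changes the dienophile to an alkyne and sets out from alcohol 29. Esterification with propiolic acid (DCC, DMAP cat., CH2Cl2, −20 °C) should give the propiolate ester F1. An alkynoate is the more reactive dienophile and has no endo/exo demand, so gentle heating (PhMe, 110 °C) should close the same two bonds to the lactone-bridged bicyclo[2.2.2]octadiene F2. Conjugate reduction of the unsaturated bridge lactone with [(Ph3P)CuH]6 and PhSiH3 (PhMe, rt), in which protonation at C4′ can only give the carbonyl-exo geometry that the bridge allows, comes back to the route at 32.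

Step 1. Enantio-induction may be incomplete, or 1,2-addition of the Grignard reagent may compete with the copper-mediated pathway. The fallback sets the stereocentre by rhodium catalysis and sets out from enone 1. 1,4-Addition of potassium vinyltrifluoroborate ([Rh(cod)2]BF4, (R)-BINAP or its antipode as required, PhMe/H2O, 100 °C) should give (3S)-2-methyl-3-vinylcyclopentan-1-one F3 as a mixture of C2 epimers that does not matter. Thermodynamic enol silylation toward the more substituted side (TMSCl, NaI, Et3N, MeCN, rt) comes back to the route at 3.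

Step 21. Chemoselectivity may be lost: the tetrahedral adduct may collapse before the quench and take up a second methyl group, which fixes the exo carbinol, or the exo epimer may be held back as its hemiketal. The fallback opens the bridge by alcoholysis and sets out from 32. NaOMe in MeOH (50 °C) should open the bridge and equilibrate the ester to the endo methyl ester F4. Excess MeLi/CeCl3 (THF, −78 → 0 °C) should then convert the ester into the tertiary alcohol and comes back to the route at 35. This variant is kept in reserve because it exposes O6, the γ-lactone and the neighbouring C9 silyl ether to methoxide.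

Further compounds
F1 | step 20 | 6α-propiolate of the spiro cyclohexadiene lactone | C#CC(=O)O[C@H]1[C@H]2[C@H](OC(=O)[C@]23CC=C(C)C=C3)[C@H](O[Si](C)(C)C(C)(C)C)[C@@H](C)[C@@H]2CCC3(OCCO3)[C@]21C
F2 | step 20 | lactone-bridged bicyclo[2.2.2]octa-diene (C4′=C5′ and C1′=C2′) | O=C1O[C@H]2[C@H]3[C@H](OC(=O)[C@]34C[C@@H]5C=C1[C@H]4C=C5C)[C@H](O[Si](C)(C)C(C)(C)C)[C@@H](C)[C@@H]3CCC4(OCCO4)[C@]32C
F3 | step 1 | (3S)-2-methyl-3-vinylcyclopentan-1-one (C2 epimers) | C=C[C@@H]1CCC(=O)C1C
F4 | step 21 | 4′-endo methyl ester 6α-alcohol | O[C@H]1[C@H]2[C@H](OC(=O)[C@]23C[C@@H]2C[C@@H](C(=O)OC)[C@H]3C=C2C)[C@H](O[Si](C)(C)C(C)(C)C)[C@@H](C)[C@@H]2CCC3(OCCO3)[C@]21C
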